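**Assumption:** the target is a planar, achiral flavonol with no stereocentre, so "single enantiomer" is taken to mean the one constitution drawn; no stereocontrol is needed.

## Retrosynthetic overview

1. Quercetin 1 already holds rings A, C and B of the target with all five hydroxyl groups in place, so no ring is built.
2. Dibromide 2 comes from 1 by twofold electrophilic bromination at C6 and C8, the only C–H positions of ring A.
3. Compound 2 is converted in one flask, through borate-masked species 3–6, into target 7 by a twofold Cu-catalysed aryl C–O coupling (C6–OMe and C8–OMe); this is the key step.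

## Route

**Step 1**
Reactants: 1 quercetin (3,5,7,3',4'-pentahydroxyflavone)
Product: 2 6,8-dibromoquercetin (6,8-dibromo-3,5,7,3',4'-pentahydroxyflavone)
Conditions: Br2 (2.1 equiv), AcOH, 20 °C, 3 h; then H2O, filter
Reagents that add atoms: bromine, BrBr
Why: Electrophilic aromatic bromination (SEAr); the phloroglucinol-type A ring is by far the most electron-rich part of 1 and C6/C8 are its only C–H positions, so two equivalents of Br2 give the 6,8-dibromide, and no stereocentre is involved.

**Step 2**
Reactants: 2 6,8-dibromoquercetin
Product: 7 3,5,7,3',4'-pentahydroxy-6,8-dimethoxyflavone (target), via borate-masked 6,8-dibromoquercetin 3 (not isolated), via borate-masked 8-bromo-6-methoxyquercetin 4 (not isolated), via borate-masked 6-bromo-8-methoxyquercetin 5 (not isolated), via borate-masked 6,8-dimethoxyquercetin 6 (not isolated)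
Conditions: B(OMe)3 (4 equiv), NaOMe (9 equiv), MeOH/NMP, rt, 30 min, degassed; CuI (20 mol %), oxalamide ligand BHMPO (20 mol %), 90 °C, 16 h, Ar; then 1 M aq. HCl, ascorbic acid, 0 °C
Reagents that add atoms: sodium methoxide, C[O-].[Na+]
Why: Proposed new method: Cu(I)/oxalamide-catalysed twofold methoxylation of a fully unprotected polyhydroxyflavonol dibromide, using Na[B(OMe)4] made in the flask as both catechol mask and slow-release methoxide donor. The catechol is tied up as spiro-borate 3, so it cannot chelate or reduce copper, be oxidised, or be O-arylated. The 3-, 5- and 7-OH groups are sodium phenoxides, which shield the pyranone from methoxide attack, and the oxido groups ortho to each C–Br pre-coordinate L·Cu(I)–OMe (ortho effect) for oxidative addition and C–O reductive elimination. This gives 4 or 5 first, then 6, and acidic work-up hydrolyses the borate to 7. Because the 5,7-dioxy A ring is symmetric, the order of the two couplings and any Wessely–Moser equilibration do not matter. The closest known reaction type is the Ullmann-type Cu-catalysed methoxylation of aryl bromides (NaOMe/CuBr methanolysis of bromophenols, and Cu/oxalamide coupling with boron-bound methoxide); it has not been shown on a free catechol-bearing flavonol or with a tetramethoxyborate mask. No stereocentre is formed.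

## Compound list

1 | quercetin (3,5,7,3',4'-pentahydroxyflavone) | O=c1c(O)c(-c2ccc(O)c(O)c2)oc2cc(O)cc(O)c12 | starting material
2 | 6,8-dibromoquercetin | O=c1c(O)c(-c2ccc(O)c(O)c2)oc2c(Br)c(O)c(Br)c(O)c12 | intermediate
3 | borate-masked 6,8-dibromoquercetin (sodium 3',4'-O-dimethoxyborate; remaining OH groups drawn protonated, sodium phenoxides in the flask) | O=c1c(O)c(-c2ccc3O[B-](OC)(OC)Oc3c2)oc2c(Br)c(O)c(Br)c(O)c12.[Na+] | intermediate (not isolated)
4 | borate-masked 8-bromo-6-methoxyquercetin (same convention) | O=c1c(O)c(-c2ccc3O[B-](OC)(OC)Oc3c2)oc2c(Br)c(O)c(OC)c(O)c12.[Na+] | intermediate (not isolated)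
5 | borate-masked 6-bromo-8-methoxyquercetin (same convention) | O=c1c(O)c(-c2ccc3O[B-](OC)(OC)Oc3c2)oc2c(OC)c(O)c(Br)c(O)c12.[Na+] | intermediate (not isolated)
6 | borate-masked 6,8-dimethoxyquercetin (same convention) | O=c1c(O)c(-c2ccc3O[B-](OC)(OC)Oc3c2)oc2c(OC)c(O)c(OC)c(O)c12.[Na+] | intermediate (not isolated)
7 | 3,5,7,3',4'-pentahydroxy-6,8-dimethoxyflavone | COc1c(O)c(OC)c2oc(-c3ccc(O)c(O)c3)c(O)c(=O)c2c1O | target

## Step count and risk

Total step count: 2. Longest linear sequence: 2 (from quercetin).

The route has only two steps, so both are ranked here, most risky first; there is no third step to name.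

**1. Step 2 (the proposed new step).** The main risks are protodebromination (giving quercetin or the monomethoxy compounds), sequestration of copper by the 3-oxido-4-keto site, and a stalled second coupling. The fallback uses known chemistry only and replaces the direct masked coupling by protect, couple, deprotect. It sets out from 2. Benzylation (BnBr, K2CO3, DMF, 60 °C) caps the 3-, 7-, 3'- and 4'-OH groups and leaves the chelated 5-OH free, giving 3,7,3',4'-tetra-O-benzyl-6,8-dibromoquercetin F1. Classical Ullmann methanolysis (NaOMe, CuBr, DMF/MeOH, 110 °C) then gives 3,7,3',4'-tetra-O-benzyl-6,8-dimethoxyquercetin F2. Hydrogenolysis (H2, Pd/C, THF/MeOH, rt) removes the four benzyl groups, and the fallback comes back to the route at 7.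

**2. Step 1.** The risks are oxidation of the free catechol or of the flavonol C2=C3 enol by bromine, and mixtures of mono- and dibromides from the poorly soluble substrate. The fallback brominates a catechol-protected substrate instead of free quercetin. It sets out from 1. Heating with Ph2CCl2 (Ph2O, 175 °C) gives 3',4'-O-(diphenylmethylene)quercetin F3. Bromination (NBS, 2.1 equiv, DMF, 0 °C) gives 6,8-dibromo-3',4'-O-(diphenylmethylene)quercetin F4. Ketal hydrolysis (AcOH/H2O 4:1, reflux), which leaves the aryl bromides untouched, brings the fallback back to the route at 2.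

## Further compounds

F1 | step 2 | 3,7,3',4'-tetra-O-benzyl-6,8-dibromoquercetin | O=c1c(OCc2ccccc2)c(-c2ccc(OCc3ccccc3)c(OCc3ccccc3)c2)oc2c(Br)c(OCc3ccccc3)c(Br)c(O)c12
F2 | step 2 | 3,7,3',4'-tetra-O-benzyl-6,8-dimethoxyquercetin | O=c1c(OCc2ccccc2)c(-c2ccc(OCc3ccccc3)c(OCc3ccccc3)c2)oc2c(OC)c(OCc3ccccc3)c(OC)c(O)c12
F3 | step 1 | 3',4'-O-(diphenylmethylene)quercetin | O=c1c(O)c(-c2ccc3OC(c4ccccc4)(c4ccccc4)Oc3c2)oc2cc(O)cc(O)c12
F4 | step 1 | 6,8-dibromo-3',4'-O-(diphenylmethylene)quercetin | O=c1c(O)c(-c2ccc3OC(c4ccccc4)(c4ccccc4)Oc3c2)oc2c(Br)c(O)c(Br)c(O)c12
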